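Labels: pinane C1–C7 (C2 spiro, C6 = CMe2 bridge); ring B = C2–Ca–Cb–Cc–Cd; ring A = Ca–Cv(=O)–Cw(Me)=Cx(OMe)–Cy(Me2)–Cz(=O).
Cuts, in retrosynthetic order: O–CH3 on Cx; Ca–Cz (Dieckmann); Cv–Cw (aldol, then oxidation); Cb–isopropyl (conjugate addition); ring B at Cd–C2 and Cc–Cb; C2=Ca (Knoevenagel) back to nopinone.
Forward order: bought pinane → alkylidene malonate → ring B by nickel reductive (3+2) with acetylene → isopropyl at Cb → chain on the surviving ester carbon → ring A last.
Enabling feature: in ring B, C2, Ca and the carbonyl carbon on Ca that becomes Cb are the β-carbon, α-carbon and ester carbon of an alkylidene malonate, and Cc–Cd is a two-carbon alkyne unit.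
Stereochemistry: C1 and C5 from (+)-β-pinene; C2 by attack anti to the C6 bridge; Cb by addition anti to the C1 side; Ca by ring closure anti to the isopropyl group.

Key step: step 3

Remark: the faces of ring B are named after the pinane carbon (C1 or C3) standing on them. Wherever Ca carries an enolisable H, the compound is carried as a mixture of Ca epimers and its SMILES leaves Ca and any transient centre open, because Ca is planarised again when ring A closes. β-Dicarbonyl compounds are drawn in the keto form except the final enol. Metal enolates and alkoxides that are only protonated on work-up are not numbered.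

**Route**

Step 1
Reactants: 1 (1R,5R)-(+)-β-pinene
Product: 3 (1S,5R)-(−)-nopinone, via ozonide 2 (not isolated)
Conditions: O3, CH2Cl2, −78 °C; then Me2S, −78 °C → rt
Reagents that add atoms: ozone O=[O+][O-]
Why: Ozonolysis of the exocyclic 1,1-disubstituted alkene with reductive work-up is the standard way to nopinone and touches no stereocentre (the descriptor of C1 changes only through a change of CIP priorities).

Step 2
Reactants: 3 (1S,5R)-(−)-nopinone; 4 dimethyl malonate
Product: 5 dimethyl 2-(6,6-dimethylbicyclo[3.1.1]hept-2-ylidene)malonate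
Conditions: TiCl4, pyridine, THF, 0 °C → rt
Reagents that add atoms: none
Why: The TiCl4/pyridine Knoevenagel condensation is the established method for condensing malonates with ketones; the buffered medium should spare the cyclobutane and no stereocentre is formed.

Step 3
Reactants: 5 dimethyl 2-(6,6-dimethylbicyclo[3.1.1]hept-2-ylidene)malonate; 6 acetylene
Product: 7 methyl 6,6-dimethyl-3'-oxospiro[bicyclo[3.1.1]heptane-2,1'-cyclopentan]-4'-ene-2'-carboxylate
Conditions: Ni(cod)2 (10 mol%), PBu3 (20 mol%), BEt3, C2H2 (1 atm), MeOH/THF, 50 °C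
Reagents that add atoms: none
Why: Proposed new method: zerovalent nickel should couple the electron-poor C2=Ca bond of 5 with acetylene by oxidative cyclisation, which makes the Cd–C2 bond and leaves an alkenylnickel unit tied to a nickel malonate enolate; methanol protonates that enolate at Ca, the alkenyl–nickel bond adds to one ester carbonyl, methoxide leaves to give the enone, and BEt3 takes divalent nickel back to zerovalent nickel. The closest known reaction type is the Ni(cod)2/PBu3/BEt3 reductive (3+2) cycloaddition of enoates with alkynes to cyclopentenones, which has not been shown for a tetrasubstituted alkylidene malonate or for acetylene itself. Ring B closes in a 5-exo-trig 1,2-addition of the alkenylnickel carbon Cc to the ester carbon that becomes Cb. The only lasting new stereocentre is spiro C2, set when nickel and the alkyne carbon reach the C2 face anti to the C6 CMe2 bridge, so that Ca ends up syn to the bridge; Ca itself is a labile β-ketoester CH. The step needs this facial selectivity, which the bridge secures, and cross-coupling in preference to acetylene oligomerisation or plain reductive vinylation, which the doubly activated alkene and a low acetylene pressure should favour; there is no regiochemical issue because acetylene is symmetrical and both esters lead to the same ketoester.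

Step 4
Reactants: 7 methyl 6,6-dimethyl-3'-oxospiro[bicyclo[3.1.1]heptane-2,1'-cyclopentan]-4'-ene-2'-carboxylate
Product: 8 methyl 6,6-dimethyl-3'-oxospiro[bicyclo[3.1.1]heptane-2,1'-cyclopentane]-2'-carboxylate
Conditions: H2 (1 atm), 10% Pd/C, EtOAc, rt
Reagents that add atoms: none
Why: Heterogeneous hydrogenation should saturate the disubstituted enone alkene Cc=Cd well before it touches the ketone or ester, and it creates no stereocentre.

Step 5
Reactants: 8 methyl 6,6-dimethyl-3'-oxospiro[bicyclo[3.1.1]heptane-2,1'-cyclopentane]-2'-carboxylate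
Product: 9 methyl 6,6-dimethyl-3'-(trifluoromethanesulfonyloxy)spiro[bicyclo[3.1.1]heptane-2,1'-cyclopentan]-2'-ene-2'-carboxylate
Conditions: NaH, Et2O, 0 °C; then Tf2O, −20 → 0 °C
Reagents that add atoms: trifluoromethanesulfonic anhydride O=S(=O)(OS(=O)(=O)C(F)(F)F)C(F)(F)F
Why: O-Sulfonylation of the sodium enolate of a cyclic β-ketoester is routine enol triflate formation and fixes the double bond between Ca and Cb.

Step 6
Reactants: 9 methyl 6,6-dimethyl-3'-(trifluoromethanesulfonyloxy)spiro[bicyclo[3.1.1]heptane-2,1'-cyclopentan]-2'-ene-2'-carboxylate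
Product: 10 methyl 6,6-dimethylspiro[bicyclo[3.1.1]heptane-2,1'-cyclopentan]-2'-ene-2'-carboxylate
Conditions: Pd(OAc)2 (cat.), PPh3, HCO2H, Bu3N, DMF, 60 °C
Reagents that add atoms: none
Why: Palladium-catalysed formate reduction of an enol triflate (oxidative addition to zerovalent palladium, formate exchange with loss of CO2, reductive elimination) replaces OTf by H and leaves the conjugated ester untouched.

Step 7
Reactants: 10 methyl 6,6-dimethylspiro[bicyclo[3.1.1]heptane-2,1'-cyclopentan]-2'-ene-2'-carboxylate
Product: 12 methyl 6,6-dimethyl-3'-(propan-2-yl)spiro[bicyclo[3.1.1]heptane-2,1'-cyclopentane]-2'-carboxylate, via silyl ketene acetal 11 (not isolated)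
Conditions: i-PrMgCl, CuBr·SMe2 (cat.), Me3SiCl, THF, −78 → −30 °C; then aq. HCl
Reagents that add atoms: isopropylmagnesium chloride CC(C)[Mg]Cl; chlorotrimethylsilane C[Si](C)(C)Cl
Why: Copper-catalysed, silyl chloride-accelerated conjugate addition of a Grignard reagent to a cyclopentene-1-carboxylate is well known; the isopropyl group should enter Cb on the C3 face because the C1 face carries the branched bridgehead with both pinane bridges, the silyl group stays only in 11, and Ca is protonated unselectively on hydrolysis.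

Step 8
Reactants: 12 methyl 6,6-dimethyl-3'-(propan-2-yl)spiro[bicyclo[3.1.1]heptane-2,1'-cyclopentane]-2'-carboxylate
Product: 13 [6,6-dimethyl-3'-(propan-2-yl)spiro[bicyclo[3.1.1]heptane-2,1'-cyclopentan]-2'-yl]methanol
Conditions: LiAlH4, THF, 0 °C → rt; then H2O, aq. NaOH
Reagents that add atoms: none
Why: LiAlH4 reduction of an ester to the primary alcohol is reliable even for hindered esters and changes no stereocentre.

Step 9
Reactants: 13 [6,6-dimethyl-3'-(propan-2-yl)spiro[bicyclo[3.1.1]heptane-2,1'-cyclopentan]-2'-yl]methanol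
Product: 14 6,6-dimethyl-3'-(propan-2-yl)spiro[bicyclo[3.1.1]heptane-2,1'-cyclopentane]-2'-carbaldehyde
Conditions: Dess–Martin periodinane, CH2Cl2, rt
Reagents that add atoms: none
Why: Dess–Martin oxidation takes a hindered primary alcohol to the aldehyde without over-oxidation.

Step 10
Reactants: 15 methyl isobutyrate; 16 propionyl chloride
Product: 17 methyl 2,2-dimethyl-3-oxopentanoate
Conditions: LiN(i-Pr)2, THF, −78 °C; then EtCOCl, −78 °C → rt
Reagents that add atoms: none
Why: C-Acylation of the lithium enolate of an α,α-disubstituted ester with an acid chloride is a standard crossed Claisen-type reaction, and the product has no acidic CH between its carbonyls, so one equivalent of base suffices.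

Step 11
Reactants: 14 6,6-dimethyl-3'-(propan-2-yl)spiro[bicyclo[3.1.1]heptane-2,1'-cyclopentane]-2'-carbaldehyde; 17 methyl 2,2-dimethyl-3-oxopentanoate
Product: 18 methyl 5-hydroxy-2,2,4-trimethyl-3-oxo-5-[6,6-dimethyl-3'-(propan-2-yl)spiro[bicyclo[3.1.1]heptane-2,1'-cyclopentan]-2'-yl]pentanoate
Conditions: LiN(i-Pr)2, 17, THF, −78 °C; then 14; AcOH, −78 °C
Reagents that add atoms: none
Why: In this directed aldol addition LiN(i-Pr)2 can enolise 17 only at the CH2 of its ethyl ketone, and the lithium enolate adds to the aldehyde carbon (future Cv) at low temperature; the new carbinol and methyl-bearing centres are oxidised or enolised later, so their configuration does not matter.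

Step 12
Reactants: 18 methyl 5-hydroxy-2,2,4-trimethyl-3-oxo-5-[6,6-dimethyl-3'-(propan-2-yl)spiro[bicyclo[3.1.1]heptane-2,1'-cyclopentan]-2'-yl]pentanoate
Product: 19 methyl 2,2,4-trimethyl-3,5-dioxo-5-[6,6-dimethyl-3'-(propan-2-yl)spiro[bicyclo[3.1.1]heptane-2,1'-cyclopentan]-2'-yl]pentanoate
Conditions: Dess–Martin periodinane, CH2Cl2, rt
Reagents that add atoms: none
Why: Dess–Martin oxidation of a β-hydroxy ketone is the usual entry to 1,3-diketones.

Step 13
Reactants: 19 methyl 2,2,4-trimethyl-3,5-dioxo-5-[6,6-dimethyl-3'-(propan-2-yl)spiro[bicyclo[3.1.1]heptane-2,1'-cyclopentan]-2'-yl]pentanoate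
Product: 20 enol triketone (target lacking the O-methyl group, ring A drawn as the Cx enol)
Conditions: LiN(i-Pr)2 (2.5 equiv), THF, −78 → 0 °C; then aq. HCl
Reagents that add atoms: none
Why: This is a Dieckmann-type cyclisation through the 1,3-diketone dianion: after Cw–H the only removable proton is Ca–H, the dianion reacts at its terminal carbon Ca with ester carbon Cz (6-exo-trig), and the product is held as its Cv/Cx enolate; the Ca–Cz bond should form on the face of Ca anti to the neighbouring isopropyl group, which puts Cz trans and Cv cis to it as the target requires.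

Step 14
Reactants: 20 enol triketone (target lacking the O-methyl group, ring A drawn as the Cx enol)
Product: 21 target compound CNP0307059.1
Conditions: Me3SiCHN2, MeOH/toluene, 0 °C → rt
Reagents that add atoms: trimethylsilyldiazomethane C[Si](C)(C)C=[N+]=[N-]
Why: A diazoalkane O-methylates the acidic cyclic 1,3-dione enol without C-methylation, and of the two enol oxygens the one on Cx, flanked only by CMe2, should be more accessible than the one on Cv beside the spiro centre and the cis isopropyl group.

**Compound list**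

1 | (1R,5R)-(+)-β-pinene | C=C1CC[C@@H]2C[C@H]1C2(C)C | starting material
2 | β-pinene ozonide (spiro 1,2,4-trioxolane on C2, formed in the flask) | C1OC2(OO1)CC[C@@H]3C[C@H]2C3(C)C | intermediate
3 | (1S,5R)-(−)-nopinone | O=C1CC[C@@H]2C[C@H]1C2(C)C | intermediate
4 | dimethyl malonate | COC(=O)CC(=O)OC | starting material
5 | dimethyl 2-(6,6-dimethylbicyclo[3.1.1]hept-2-ylidene)malonate (pinane centres as in 3) | COC(=O)C(C(=O)OC)=C1CC[C@@H]2C[C@H]1C2(C)C | intermediate
6 | acetylene | C#C | starting material
7 | methyl 6,6-dimethyl-3'-oxospiro[bicyclo[3.1.1]heptane-2,1'-cyclopentan]-4'-ene-2'-carboxylate (keto form; olefinic Cd on C2 anti to the C6 bridge, Ca syn to it) | COC(=O)C1C(=O)C=C[C@@]12CC[C@@H]3C[C@H]2C3(C)C | intermediate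
8 | methyl 6,6-dimethyl-3'-oxospiro[bicyclo[3.1.1]heptane-2,1'-cyclopentane]-2'-carboxylate | COC(=O)C1C(=O)CC[C@@]12CC[C@@H]3C[C@H]2C3(C)C | intermediate
9 | methyl 6,6-dimethyl-3'-(trifluoromethanesulfonyloxy)spiro[bicyclo[3.1.1]heptane-2,1'-cyclopentan]-2'-ene-2'-carboxylate | COC(=O)C1=C(OS(=O)(=O)C(F)(F)F)CC[C@@]12CC[C@@H]3C[C@H]2C3(C)C | intermediate
10 | methyl 6,6-dimethylspiro[bicyclo[3.1.1]heptane-2,1'-cyclopentan]-2'-ene-2'-carboxylate | COC(=O)C1=CCC[C@@]12CC[C@@H]3C[C@H]2C3(C)C | intermediate
11 | trimethylsilyl ketene acetal of 12 (formed in the flask) | COC(O[Si](C)(C)C)=C1[C@@H](C(C)C)CC[C@@]12CC[C@@H]3C[C@H]2C3(C)C | intermediate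
12 | methyl 6,6-dimethyl-3'-(propan-2-yl)spiro[bicyclo[3.1.1]heptane-2,1'-cyclopentane]-2'-carboxylate (isopropyl on the C3 face of ring B) | COC(=O)C1[C@@H](C(C)C)CC[C@@]12CC[C@@H]3C[C@H]2C3(C)C | intermediate
13 | [6,6-dimethyl-3'-(propan-2-yl)spiro[bicyclo[3.1.1]heptane-2,1'-cyclopentan]-2'-yl]methanol | OCC1[C@@H](C(C)C)CC[C@@]12CC[C@@H]3C[C@H]2C3(C)C | intermediate
14 | 6,6-dimethyl-3'-(propan-2-yl)spiro[bicyclo[3.1.1]heptane-2,1'-cyclopentane]-2'-carbaldehyde | O=CC1[C@@H](C(C)C)CC[C@@]12CC[C@@H]3C[C@H]2C3(C)C | intermediate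
15 | methyl isobutyrate | CC(C)C(=O)OC | starting material
16 | propionyl chloride | CCC(Cl)=O | starting material
17 | methyl 2,2-dimethyl-3-oxopentanoate | CCC(=O)C(C)(C)C(=O)OC | intermediate
18 | methyl 5-hydroxy-2,2,4-trimethyl-3-oxo-5-(spiro ring B-2'-yl)pentanoate (aldol adduct) | COC(=O)C(C)(C)C(=O)C(C)C(O)C1[C@@H](C(C)C)CC[C@@]12CC[C@@H]3C[C@H]2C3(C)C | intermediate
19 | methyl 2,2,4-trimethyl-3,5-dioxo-5-(spiro ring B-2'-yl)pentanoate (diketo ester) | COC(=O)C(C)(C)C(=O)C(C)C(=O)C1[C@@H](C(C)C)CC[C@@]12CC[C@@H]3C[C@H]2C3(C)C | intermediate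
20 | enol triketone, the target lacking its O-methyl group, ring A drawn as the Cx enol (Cz on the C1 face, Cv and isopropyl on the C3 face) | OC1=C(C)C(=O)[C@@]2(C(=O)C1(C)C)[C@@H](C(C)C)CC[C@@]21CC[C@@H]2C[C@H]1C2(C)C | intermediate
21 | CNP0307059.1 | COC1=C(C)C(=O)[C@@]2(C(=O)C1(C)C)[C@@H](C(C)C)CC[C@@]21CC[C@@H]2C[C@H]1C2(C)C | target

**Count and risks**

Total steps: 14. Longest linear sequence: 13 (steps 1–9 and 11–14); step 10 is a one-step side branch.

Step 3 (carries the label). Nickel-mediated oligomerisation of acetylene may outrun the cross-coupling, the fully substituted β-carbon C2 may not enter oxidative cyclisation, or the sequence may stop at reductive vinylation without attack on the ester. The fallback uses known chemistry and sets out from 5. CuI-catalysed conjugate addition of but-3-enylmagnesium bromide (Me3SiCl, THF, −30 °C), again anti to the C6 bridge, would give dimethyl 2-[2-(but-3-en-1-yl)-6,6-dimethylbicyclo[3.1.1]hept-2-yl]malonate F1. Half-saponification (KOH, MeOH/H2O) would give the malonic half ester 2-[2-(but-3-en-1-yl)-6,6-dimethylbicyclo[3.1.1]hept-2-yl]-3-methoxy-3-oxopropanoic acid F2. Decarboxylative Mannich methylenation (paraformaldehyde, Et2NH, reflux) would give the α-methylene ester methyl 2-[2-(but-3-en-1-yl)-6,6-dimethylbicyclo[3.1.1]hept-2-yl]acrylate F3. Ring-closing metathesis with the second-generation Grubbs catalyst RuCl2(=CHPh)(H2IMes)(PCy3) would then close ring B between Ca and Cb and come back to the route at 10, so that steps 4 to 6 fall away.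

Step 7. Facial selectivity at Cb may be poor, because the bias comes from a spiro centre that is not adjacent to Cb. The fallback relies on catalyst control and sets out from 9. Fe(acac)3-catalysed cross-coupling with i-PrMgCl (THF/NMP, −30 °C) would give the β-isopropyl enoate methyl 6,6-dimethyl-3'-(propan-2-yl)spiro[bicyclo[3.1.1]heptane-2,1'-cyclopentan]-2'-ene-2'-carboxylate F4. LiOH hydrolysis would give the corresponding enoic acid F5. Hydrogenation with Ru(OAc)2[(S)-BINAP] or its mirror image, whichever ligand antipode delivers H2 to the C1 face, would give the cis acid F6. Esterification with Me3SiCHN2 comes back to the route at 12, as the Ca epimer with ester and isopropyl cis, which serves equally well because Ca is planarised in step 13.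

Step 13. Bond formation at the congested Ca may lose out to O-acylation of the enolate (enol lactone formation), or the second deprotonation at Ca may be incomplete. The fallback uses a slimmer electrophile and sets out from 14. The aldol partner is changed to 2,2-dimethyl-3-oxopentanenitrile F7, made from isobutyronitrile, LiN(i-Pr)2 and propionyl chloride. Aldol addition of its lithium enolate to 14 would give the hydroxy keto nitrile F8, and Dess–Martin oxidation the diketo nitrile F9. LiN(i-Pr)2 (2.5 equiv) should then close ring A by Thorpe-type addition of the dianion terminus Ca to the nitrile carbon, giving the cyclic Cz imine F10. Aqueous HCl hydrolyses the imine and comes back to the route at 20.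

**Further compounds**

F1 | step 3 | dimethyl 2-[2-(but-3-en-1-yl)-6,6-dimethylbicyclo[3.1.1]hept-2-yl]malonate (butenyl anti to the C6 bridge) | COC(=O)C(C(=O)OC)[C@@]1(CCC=C)CC[C@@H]2C[C@H]1C2(C)C
F2 | step 3 | 2-[2-(but-3-en-1-yl)-6,6-dimethylbicyclo[3.1.1]hept-2-yl]-3-methoxy-3-oxopropanoic acid | COC(=O)C(C(=O)O)[C@@]1(CCC=C)CC[C@@H]2C[C@H]1C2(C)C
F3 | step 3 | methyl 2-[2-(but-3-en-1-yl)-6,6-dimethylbicyclo[3.1.1]hept-2-yl]acrylate | COC(=O)C(=C)[C@@]1(CCC=C)CC[C@@H]2C[C@H]1C2(C)C
F4 | step 7 | methyl 6,6-dimethyl-3'-(propan-2-yl)spiro[bicyclo[3.1.1]heptane-2,1'-cyclopentan]-2'-ene-2'-carboxylate | COC(=O)C1=C(C(C)C)CC[C@@]12CC[C@@H]3C[C@H]2C3(C)C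
F5 | step 7 | 6,6-dimethyl-3'-(propan-2-yl)spiro[bicyclo[3.1.1]heptane-2,1'-cyclopentan]-2'-ene-2'-carboxylic acid | OC(=O)C1=C(C(C)C)CC[C@@]12CC[C@@H]3C[C@H]2C3(C)C
F6 | step 7 | cis-6,6-dimethyl-3'-(propan-2-yl)spiro[bicyclo[3.1.1]heptane-2,1'-cyclopentane]-2'-carboxylic acid (CO2H and isopropyl both on the C3 face) | OC(=O)[C@H]1[C@@H](C(C)C)CC[C@@]12CC[C@@H]3C[C@H]2C3(C)C
F7 | step 13 | 2,2-dimethyl-3-oxopentanenitrile | CCC(=O)C(C)(C)C#N
F8 | step 13 | 5-hydroxy-2,2,4-trimethyl-3-oxo-5-(spiro ring B-2'-yl)pentanenitrile | N#CC(C)(C)C(=O)C(C)C(O)C1[C@@H](C(C)C)CC[C@@]12CC[C@@H]3C[C@H]2C3(C)C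
F9 | step 13 | 2,2,4-trimethyl-3,5-dioxo-5-(spiro ring B-2'-yl)pentanenitrile | N#CC(C)(C)C(=O)C(C)C(=O)C1[C@@H](C(C)C)CC[C@@]12CC[C@@H]3C[C@H]2C3(C)C
F10 | step 13 | Cz imine of triketone 20 (Cx enol) | OC1=C(C)C(=O)[C@@]2(C(=N)C1(C)C)[C@@H](C(C)C)CC[C@@]21CC[C@@H]2C[C@H]1C2(C)C
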